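The runs are simulated on assumed constants; noise was put on by code.

3 questions are put to flasks that differ in the amount of Q.

the same everywhere: J 0.20 M

| charge | Z | Q | temperature | remark | time |
|---|---|---|---|---|---|
| amber | 0.24 M | 2.9 mM | 20 °C | run made earlier |  |
| teal | 0.24 M | 28 mM | 35 °C | run made earlier |  |
| east | 0.240 M | 30 mM | 35 °C |  | 4.0 d |
| south-west | 0.240 M | 20 mM | 35 °C |  | 4.0 d |
| north-east | 0.240 M | 8.0 mM | 35 °C |  | 4.0 d |
| south-east | 0.240 M | 40 mM | 35 °C |  | 4.0 d |
| north | 0.240 M | 4.0 mM | 35 °C |  | 4.0 d |
| south | 0.240 M | 11 mM | 35 °C |  | 4.0 d |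

| run | time / d | E / % | J / % |
|---|---|---|---|
| amber | 0.625 | 0 | 99.2 |
| amber | 2.00 | 3.0 | 97.5 |
| amber | 4.00 | 3.2 | 94.8 |
| amber | 6.00 | 5.3 | 93.0 |
| teal | 0.333 | 7.8 | 85.1 |
| teal | 1.04 | 26.8 | 66.5 |
| teal | 1.67 | 38.1 | 54.8 |
| teal | 3.00 | 58.5 | 38.2 |

(each reading ± 1 percentage point)

- the flasks by amount of E, in percent of the J charged, highest first, at 4.0 d (east / south-west / north-east / south-east / north / south)
- the amount of E, in percent of the J charged of the flask you put first, at 4.0 d
- the amount of E, in percent of the J charged of the flask you put last, at 4.0 d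

Two chemists argue from the teal run. The first holds a straight line: E grows in step with Q times time. Teal shows 26.8 % of E after 1.04 d. Scaled by that product, north gets 14.7 %. East gets 110 % and south-east 147 %. Both pass the 100 percent that the charge allows, so this view cannot rank those two flasks.

The second chemist objects that J and Z are spent as E forms. J is the limiting reagent. She carries a log gap: the natural logarithm of the share of Z unspent over the share of J not yet E, both counted from E. If the rate goes with Q, J and Z, this gap grows in step with Q, time and the excess of Z over J. Teal's last reading gives 0.211.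

Scaled to south-east, the gap is 0.402, which she turns into 74.8 % of E. Scaled to north, it is 0.0402, which gives 19.7 %.

The forecast stands on her side, with a lower figure for north: south-east > east > south-west > south > north-east > north, top 75 %, low 18 %. Its ground: “Taking rate ∝ Q, E rises with Q”.

The simulation gives south-east > east > south-west > south > north-east > north, with 77.4 % in south-east and 16.6 % in north.

    X → G (k = 1.13 /h, Ea = 92.0 kJ/mol)
    G → Q + E (k = 0.883 /h, Ea = 92.0 kJ/mol)
    J + Q ⇌ D (K = 4.90 /M, k = 5.50 /M/h, Ea = 55.0 kJ/mol, ΔH = −68.0 kJ/mol)
    Z + D ⇌ X (K = 266 /M, k = 1.16 /M/h, Ea = 77.0 kJ/mol, ΔH = −23.0 kJ/mol)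
    X → Uj (k = 0.00147 /h, Ea = 120 kJ/mol)
    (constants at 35 °C)

South-east falls short of the full charge through the return of D to J + Q together with the time allowed: without that return it gives 98.5 %, and by 40.0 d it gives 99.8 %, against 77.4 %. The falling level of Z is a further part: south-east, with Z held at its charge, gives 92.9 %. In north, holding Z at its charge moves E from 16.6 % to 17.4 %, so falling Z is not the reason for its low figure. That low end is the straight line's region, with its 14.7 % against 16.6 %. South-east's E reads back as a log gap of 0.451, against 0.402 scaled from teal. A neighbour of north with 0.050 M of J has a scaled gap of 0.191, which means 21.0 % of E, and that flask gives 26.8 %.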